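**Design of a synthesis of biflavone 14 by twofold ketone-directed C5 hydroxylation**

## The problem

- Target 14 is a biflavone in which C8 of a 5-hydroxy-7-methoxy-2-(4-methoxyphenyl)chromen-4-one (unit 1) is joined through an ether oxygen to the para carbon of ring B of a 5,7-dihydroxy-2-phenylchromen-4-one (unit 2). It has no stereocentre.
- The difficulty is regiochemical. Ring A of unit 1 is fully differentiated (free hydroxyl at C5, methyl ether at C7, aryl ether at C8), and of the five phenolic oxygens of the molecule two are methylated and three are free.
- If ring A of unit 1 is brought in with its C5 oxygen, the acyl-bearing carbon C4a is flanked by two oxygens. Ring C can then close on either, giving the 8-aryloxy or the 6-aryloxy flavone, and hot acid can interconvert the two (Wessely–Moser rearrangement).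
- The diaryl ether has to be formed at an oxygen that sits between the C7 methoxy group and the ring oxygen O1.
- Several groups are fragile. Ring C of a chromone opens in hot alkali. The oxygen-rich rings are open to one-electron oxidation. A 5-hydroxy-8-aryloxy ring is a para-alkoxyphenol that oxidants can convert into a quinone. The last phenol must be freed without touching two methyl ethers.
- The feature that the plan exploits is that in each chromone C5–H lies peri to the C4 carbonyl and is the only C–H that can reach a five-membered metallacycle through the carbonyl oxygen. Both C5 oxygens can therefore be left out until the end, and ring A of unit 1 can come from a ketone with a single ortho hydroxyl.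

## Retrosynthesis

**14 from 13.** The last cut is the acetyl–oxygen bond at O7 of unit 2. The acetate serves the oxidation that precedes it by keeping ring A of unit 2 electron-poor; a free phenol or an ether there would be attacked by the oxidant. It is also removable with methanol and mild base at room temperature without touching the methyl ethers or the chromones. The forward step need only be a clean transesterification.

**13 from 11.** Both C5–O bonds are cut back to C–H, with the bis(trifluoroacetate) 12 as the species that leaves the catalytic cycle. The neighbouring cuts are worse: closing ring C of unit 1 on a ring A with two ortho oxygens, or forming the ether on a finished 5-hydroxyflavone. This cut instead removes the atom that causes the ambiguity. Precursor 11 is simpler where it matters, since each ring A has one oxygen ortho to the acyl carbon and no 5-hydroxyl needs protection upstream. The forward reaction must oxidise two sites selectively in a molecule with three oxygen-rich rings and stop at the phenol stage.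

**11 from 10.** The acetyl–oxygen bond is cut. Phenol 10 has a single free hydroxyl, so no selectivity is asked of the acylation.

**10 from 9, and 9 from 7 and 8.** Ring C of unit 2 is cut at O1–C2 (oxidative cyclisation of a 2'-hydroxychalcone), then the enone double bond of 9 is cut by a retro-aldol condensation. Bringing in unit 2 as a complete 4'-fluoroflavone and forming the ether last would be more convergent. A fluoride para to a vinylogous ketone is, however, a much weaker partner for aromatic substitution than one para to a formyl group, and the hindered phenoxide of 5 needs the better electrophile. Ketone 8 has one hydroxyl ortho to the acetyl group, so closure is unambiguous. The aldol step has to spare the flavone already present in 7.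

**7 from 5 and 6.** The aryl–oxygen bond of the ether is cut on the side of unit 2. The formyl group of 6 activates the fluoride for nucleophilic aromatic substitution and then becomes C2 of unit 2. Flavone 5 has one phenol, so no selectivity question arises.

**5 from 4, and 4 from 2 and 3.** Ring C of unit 1 is cut in the same two operations. In 2 only O2 is ortho to the acetyl group; O3 is meta, cannot close a six-membered ring, and must become the C8 hydroxyl. This is where deferring the C5 oxygen pays off.

**2 from 1.** The methyl–O4 bond is cut. Triol 1 is a cheap catalogue compound. A borate ester ties up its 2,3-diol, so the most acidic hydroxyl, para to the acetyl group, is the only one free for methylation.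

## Roads not taken

**Alternative 1:** Ring C of unit 1 is cut at C4a–C4, C4–C3 and O1–C2, back to the aryl iodide A2 (methyl 4-[4-(benzyloxy)-2,6-dihydroxy-3-iodophenoxy]benzoate), a one-carbon carbonyl unit and the alkyne A3 (1-ethynyl-4-methoxybenzene).
- Forward step: a carbonylative Sonogashira coupling under zerovalent palladium gives an ortho-hydroxyaryl ynone, which closes through the C8a hydroxyl to chromone A1.
- Merits: the C5 oxygen is present from the start as a benzyl ether. The regiochemistry is fixed by symmetry, because the parent of A2 has two equivalent positions for iodination and only the hydroxyl ortho to the ynone can close. Three bonds form in one step, and no oxidant meets the finished skeleton.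
- Weak points: oxidative addition into an iodide flanked by two ortho oxygens on a very electron-rich ring is slow. The ynone can close in the 5-exo mode to an aurone. Iodination must stop at one iodine. The symmetric tetraoxygenated benzene behind A2 needs several steps of its own.
- After the key step, A1 still needs O7 methylation, conversion of the benzoate into the chromone of unit 2 with a protected ortho-hydroxyacetophenone, and two kinds of deprotection.
- Comparison: this road is safer than the chosen plan in its oxidation-state bookkeeping. The chosen plan sets against it nine steps from four catalogue compounds, one protecting group, and a key step with direct precedent on flavones.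

**Alternative 2:** Ring A of unit 1 is cut at C8–C8a and C4a–C5, back to the bromopyranone A5 (5-bromo-2-(4-methoxyphenyl)-4H-pyran-4-one) and the vinylketene silyl acetal A6.
- Forward step: the diene adds across C5=C6 of A5 and the adduct aromatises by two eliminations (bromide, and one alkoxy group of the acetal) to give A4.
- Merits: the three oxygen functions of ring A arrive already differentiated. Regiochemistry is set by polarity, since the nucleophilic diene terminus goes to C6 of the pyranone, the β-carbon of the enone. It is the most convergent of the four roads, and no oxidant is needed.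
- Weak points: a 2-aryl-4-pyranone is a vinylogous ester with aromatic character and a poor dienophile. Dienes of this kind are established with quinones and with strongly activated chromones, not with a pyranone activated by bromine alone. Forcing conditions would endanger the silyl ketene acetal.
- A6 needs a defined geometry at its aryloxy terminus and several steps from an aryloxyacetoacetate. The aromatisation must expel the alkoxy group and not the silyloxy group, or C5 ends as a methyl ether.
- A4 still has to be carried from benzoate to chromone for unit 2.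
- Comparison: on paper this road beats the chosen plan in convergence and in sparing the skeleton any oxidant. The chosen plan offers a key step precedented on its own substrate class and far simpler starting materials.

**Alternative 3:** The O1–C8a bond of unit 1 is cut back to C8a–H of the 1,3-diketone A8 (methyl 4-{2,4-dimethoxy-5-[3-(4-methoxyphenyl)-3-oxopropanoyl]phenoxy}benzoate).
- Forward step: anodic oxidation of the enolised diketone lets the enol oxygen attack C8a, with loss of two electrons and two protons, to give A7.
- Merits: like the chosen plan it turns a ring A C–H into C–O, but early and on a small intermediate, so a failure costs little. The closure site is unique because the other ortho position carries a methoxy group. The C5 methyl ether can later be cleaved selectively by chelation to the C4 carbonyl. Electricity is the only oxidant.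
- Weak points: anodic dehydrogenative closure of ring C of a chromone from an aryl 1,3-diketone is not an established reaction. The enol is the most easily oxidised site, and its radical tends to dimerise or to be oxidised further at the central carbon. C8a is meta to both methoxy groups, so the arene radical cation carries little charge there.
- A7 still needs the C5 demethylation and the whole of unit 2, with protecting groups for two hydroxyls.
- Comparison: this road places its risk earlier than the chosen plan, which is a real advantage. The chosen plan places it last but on a reaction known for flavones, and it is shorter by several steps.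

Key step: step 8

Remark: 14 has no stereocentre. The only stereochemical element on the route is the E double bond of chalcones 4 and 9, which disappears on cyclisation.

## Route

Step 1
Reactants: 1 2,3,4-trihydroxyacetophenone (gallacetophenone)
Product: 2 1-(2,3-dihydroxy-4-methoxyphenyl)ethanone
Conditions: Na2B4O7·10H2O, aq. NaOH, Me2SO4, rt; then HCl
Reagents that add atoms: dimethyl sulfate, COS(=O)(=O)OC
Why: Borate binds the 2,3-diol as a cyclic ester, so only the most acidic hydroxyl (O4, para to the acetyl group) is free for Williamson O-methylation; acid then releases the diol. This is selective alkylation under borate masking, known for 2,3,4-trihydroxyaryl carbonyl compounds.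

Step 2
Reactants: 2 1-(2,3-dihydroxy-4-methoxyphenyl)ethanone; 3 4-methoxybenzaldehyde
Product: 4 (E)-1-(2,3-dihydroxy-4-methoxyphenyl)-3-(4-methoxyphenyl)prop-2-en-1-one
Conditions: KOH (50% aq.), EtOH, N2, rt; then HCl
Reagents that add atoms: none
Why: Claisen–Schmidt condensation: the enolate of 2 adds to the non-enolisable aldehyde 3 and the aldol loses water by an E1cB path to the conjugated E-enone. Exclusion of air protects the catechol-type dianion.

Step 3
Reactants: 4 (E)-1-(2,3-dihydroxy-4-methoxyphenyl)-3-(4-methoxyphenyl)prop-2-en-1-one
Product: 5 8-hydroxy-7-methoxy-2-(4-methoxyphenyl)-4H-chromen-4-one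
Conditions: I2 (10 mol%), DMSO, 120 °C
Reagents that add atoms: none
Why: Iodine-mediated oxidative cyclisation of a 2'-hydroxychalcone: the hydroxyl ortho to the carbonyl closes by 6-endo oxa-Michael addition, and iodination with loss of HI gives the C2=C3 bond while DMSO reoxidises HI. The hydroxyl meta to the acyl group cannot reach and ends as the C8 hydroxyl.

Step 4
Reactants: 5 8-hydroxy-7-methoxy-2-(4-methoxyphenyl)-4H-chromen-4-one; 6 4-fluorobenzaldehyde
Product: 7 4-{[7-methoxy-2-(4-methoxyphenyl)-4-oxo-4H-chromen-8-yl]oxy}benzaldehyde
Conditions: K2CO3, DMF, 120 °C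
Reagents that add atoms: none
Why: Nucleophilic aromatic substitution: the para formyl group stabilises the Meisenheimer intermediate and fluoride is the best leaving group for this mechanism, which lets even a phenoxide with two ortho substituents react. 5 has only one phenol.

Step 5
Reactants: 7 4-{[7-methoxy-2-(4-methoxyphenyl)-4-oxo-4H-chromen-8-yl]oxy}benzaldehyde; 8 2,4-dihydroxyacetophenone
Product: 9 (E)-1-(2,4-dihydroxyphenyl)-3-(4-{[7-methoxy-2-(4-methoxyphenyl)-4-oxo-4H-chromen-8-yl]oxy}phenyl)prop-2-en-1-one
Conditions: 8 (2 equiv), KOH (aq.), EtOH/THF, N2, rt; then dil. HCl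
Reagents that add atoms: none
Why: Claisen–Schmidt condensation as in step 2, with the cheap ketone in excess and the non-enolisable aldehyde limiting; dehydration gives the E-enone. The flavone of 7, with donors at C7 and on ring B, is a poor acceptor for hydroxide at room temperature.

Step 6
Reactants: 9 (E)-1-(2,4-dihydroxyphenyl)-3-(4-{[7-methoxy-2-(4-methoxyphenyl)-4-oxo-4H-chromen-8-yl]oxy}phenyl)prop-2-en-1-one
Product: 10 7-hydroxy-2-(4-{[7-methoxy-2-(4-methoxyphenyl)-4-oxo-4H-chromen-8-yl]oxy}phenyl)-4H-chromen-4-one
Conditions: I2 (10 mol%), DMSO, 120 °C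
Reagents that add atoms: none
Why: The same iodine-mediated oxidative cyclisation as in step 3; only the hydroxyl ortho to the carbonyl can close ring C of unit 2, and the para hydroxyl is left as the C7 phenol. The existing flavone is inert to these conditions.

Step 7
Reactants: 10 7-hydroxy-2-(4-{[7-methoxy-2-(4-methoxyphenyl)-4-oxo-4H-chromen-8-yl]oxy}phenyl)-4H-chromen-4-one
Product: 11 2-(4-{[7-methoxy-2-(4-methoxyphenyl)-4-oxo-4H-chromen-8-yl]oxy}phenyl)-4-oxo-4H-chromen-7-yl acetate
Conditions: Ac2O, pyridine, DMAP (cat.), CH2Cl2, rt
Reagents that add atoms: acetic anhydride, CC(=O)OC(C)=O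
Why: Nucleophile-catalysed O-acylation of the only free phenol. The acetate lowers the electron density of ring A of unit 2 before the oxidation.

Step 8
Reactants: 11 2-(4-{[7-methoxy-2-(4-methoxyphenyl)-4-oxo-4H-chromen-8-yl]oxy}phenyl)-4-oxo-4H-chromen-7-yl acetate
Product: 13 5-hydroxy-2-(4-{[5-hydroxy-7-methoxy-2-(4-methoxyphenyl)-4-oxo-4H-chromen-8-yl]oxy}phenyl)-4-oxo-4H-chromen-7-yl acetate, via C5-bis(trifluoroacetate) ester 12 (not isolated)
Conditions: [RuCl2(p-cymene)]2 (10 mol%), PhI(OCOCF3)2 (5 equiv), CF3CO2H/(CF3CO)2O, 80 °C; then aq. Na2S2O3/NaHCO3, rt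
Reagents that add atoms: [bis(trifluoroacetoxy)iodo]benzene, O=C(OI(OC(=O)C(F)(F)F)c1ccccc1)C(F)(F)F; trifluoroacetic acid, OC(=O)C(F)(F)F (solvent whose carboxylate exchanges with that of the oxidant; one trifluoroacetate oxygen stays at each C5)
Why: Each C4 carbonyl oxygen binds a cationic divalent ruthenium trifluoroacetate, and carboxylate-assisted concerted metalation–deprotonation at the peri carbon C5 gives a five-membered ruthenacycle. PhI(OCOCF3)2 oxidises it to tetravalent ruthenium, and C–O reductive elimination releases the aryl trifluoroacetate and divalent ruthenium; the two chromones react independently, so 12 is reached through either mono-ester. The closest known reaction type is the ruthenium-catalysed ketone-directed ortho C–H hydroxylation of flavones and chromones at C5 with the same oxidant, here applied twice in one molecule. No ring is closed and no stereocentre is formed. Site selectivity is what the step needs: in each chromone C5–H is the only C–H from which the C4 carbonyl can form a five-membered metallacycle (C3–H would need a four-membered one and the ring B hydrogens are out of reach), and once C5 is substituted the carbonyl has no second ortho C–H, so the reaction stops. Chemoselectivity against one-electron oxidation of the oxygen-rich rings rests on protonation of the chromones in CF3CO2H, on the acetyl group on ring A of unit 2, and on each new oxygen staying masked as an electron-poor trifluoroacetate until the oxidant has been reduced. Aqueous hydrogencarbonate then cleaves only the two trifluoroacetates, which are far more labile than the acetate, and each freed hydroxyl is held in a hydrogen bond to its carbonyl.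

Step 9
Reactants: 13 5-hydroxy-2-(4-{[5-hydroxy-7-methoxy-2-(4-methoxyphenyl)-4-oxo-4H-chromen-8-yl]oxy}phenyl)-4-oxo-4H-chromen-7-yl acetate
Product: 14 8-[4-(5,7-dihydroxy-4-oxo-4H-chromen-2-yl)phenoxy]-5-hydroxy-7-methoxy-2-(4-methoxyphenyl)-4H-chromen-4-one
Conditions: K2CO3, MeOH/THF, 0 °C to rt; then dil. HCl
Reagents that add atoms: none
Why: Base-mediated transesterification of an aryl acetate with methanol; the phenoxide is a good leaving group. Aryl methyl ethers, the diaryl ether and both chromones are inert at room temperature.

## Compound list

1 | 2,3,4-trihydroxyacetophenone (gallacetophenone) | CC(=O)c1ccc(O)c(O)c1O | starting material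
2 | 1-(2,3-dihydroxy-4-methoxyphenyl)ethanone | CC(=O)c1ccc(OC)c(O)c1O | intermediate
3 | 4-methoxybenzaldehyde | COc1ccc(C=O)cc1 | starting material
4 | (E)-1-(2,3-dihydroxy-4-methoxyphenyl)-3-(4-methoxyphenyl)prop-2-en-1-one | COc1ccc(/C=C/C(=O)c2ccc(OC)c(O)c2O)cc1 | intermediate
5 | 8-hydroxy-7-methoxy-2-(4-methoxyphenyl)-4H-chromen-4-one | COc1ccc(-c2cc(=O)c3ccc(OC)c(O)c3o2)cc1 | intermediate
6 | 4-fluorobenzaldehyde | O=Cc1ccc(F)cc1 | starting material
7 | 4-{[7-methoxy-2-(4-methoxyphenyl)-4-oxo-4H-chromen-8-yl]oxy}benzaldehyde | COc1ccc(-c2cc(=O)c3ccc(OC)c(Oc4ccc(C=O)cc4)c3o2)cc1 | intermediate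
8 | 2,4-dihydroxyacetophenone | CC(=O)c1ccc(O)cc1O | starting material
9 | (E)-1-(2,4-dihydroxyphenyl)-3-(4-{[7-methoxy-2-(4-methoxyphenyl)-4-oxo-4H-chromen-8-yl]oxy}phenyl)prop-2-en-1-one | COc1ccc(-c2cc(=O)c3ccc(OC)c(Oc4ccc(/C=C/C(=O)c5ccc(O)cc5O)cc4)c3o2)cc1 | intermediate
10 | 7-hydroxy-2-(4-{[7-methoxy-2-(4-methoxyphenyl)-4-oxo-4H-chromen-8-yl]oxy}phenyl)-4H-chromen-4-one | COc1ccc(-c2cc(=O)c3ccc(OC)c(Oc4ccc(-c5cc(=O)c6ccc(O)cc6o5)cc4)c3o2)cc1 | intermediate
11 | 2-(4-{[7-methoxy-2-(4-methoxyphenyl)-4-oxo-4H-chromen-8-yl]oxy}phenyl)-4-oxo-4H-chromen-7-yl acetate | COc1ccc(-c2cc(=O)c3ccc(OC)c(Oc4ccc(-c5cc(=O)c6ccc(OC(C)=O)cc6o5)cc4)c3o2)cc1 | intermediate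
12 | 2-(4-{[7-methoxy-2-(4-methoxyphenyl)-4-oxo-5-(trifluoroacetoxy)-4H-chromen-8-yl]oxy}phenyl)-4-oxo-5-(trifluoroacetoxy)-4H-chromen-7-yl acetate | COc1ccc(-c2cc(=O)c3c(OC(=O)C(F)(F)F)cc(OC)c(Oc4ccc(-c5cc(=O)c6c(OC(=O)C(F)(F)F)cc(OC(C)=O)cc6o5)cc4)c3o2)cc1 | intermediate
13 | 5-hydroxy-2-(4-{[5-hydroxy-7-methoxy-2-(4-methoxyphenyl)-4-oxo-4H-chromen-8-yl]oxy}phenyl)-4-oxo-4H-chromen-7-yl acetate | COc1ccc(-c2cc(=O)c3c(O)cc(OC)c(Oc4ccc(-c5cc(=O)c6c(O)cc(OC(C)=O)cc6o5)cc4)c3o2)cc1 | intermediate
14 | 8-[4-(5,7-dihydroxy-4-oxo-4H-chromen-2-yl)phenoxy]-5-hydroxy-7-methoxy-2-(4-methoxyphenyl)-4H-chromen-4-one | COc1ccc(-c2cc(=O)c3c(O)cc(OC)c(Oc4ccc(-c5cc(=O)c6c(O)cc(O)cc6o5)cc4)c3o2)cc1 | target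

## Step count and risks

Total step count: 9. Longest linear sequence: 9 steps (1 to 14); compounds 3, 6 and 8 enter as purchased.

**Step 8 (key step).**
- What may go wrong: one-electron oxidation of the oxygen-rich rings of unit 1 by the trivalent iodine reagent could outrun cycloruthenation and degrade the substrate. The second hydroxylation could stall while oxidant is consumed unproductively. Traces of water in hot acid could open and reclose ring C of unit 1 (Wessely–Moser isomerisation).
- Exchange of the acetyl group for a trifluoroacetyl group in the acid anhydride medium would be harmless, since step 9 converges on 14.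
- Fallback, from 11 to 13: an iridium-catalysed ketone-directed ortho C–H borylation ([Ir(OMe)(cod)]2, AsPh3, B2pin2, hydrocarbon solvent, 120 °C) should give the 5,5''-bis(pinacolatoboryl) derivative F1. Oxidation of both C–B bonds with NaBO3·4H2O in THF/water then gives 13. This removes both the iodine oxidant and the acid. Any 14 formed by concurrent loss of the acetate is the product of step 9 anyway.

**Step 5.**
- What may go wrong: the dianion of 8 enolises reluctantly, so aldol addition may be slow. Meanwhile hydroxide can attack C2 of the flavone in 7 and open ring C, or the aldehyde can disproportionate.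
- Fallback, from 7 and 8 to 10: pyrrolidine in ethanol at reflux condenses the two through the enamine and iminium ions, and oxa-Michael closure gives the racemic flavanone 7-hydroxy-2-(4-{[7-methoxy-2-(4-methoxyphenyl)-4-oxo-4H-chromen-8-yl]oxy}phenyl)chroman-4-one F2. Dehydrogenation with I2 in DMSO at 120 °C then gives 10. No hydroxide is used.

**Step 2.**
- What may go wrong: the catechol-type dianion of 2 may oxidise in strong base, and a doubly deprotonated ketone enolises slowly.
- Fallback, from 2 to 5:
  - Benzylation of the non-chelated O3 (BnBr, K2CO3, acetone) gives 1-(3-benzyloxy-2-hydroxy-4-methoxyphenyl)ethanone F3.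
  - Claisen–Schmidt condensation with 3 gives (E)-1-(3-benzyloxy-2-hydroxy-4-methoxyphenyl)-3-(4-methoxyphenyl)prop-2-en-1-one F4.
  - I2 in DMSO gives 8-benzyloxy-7-methoxy-2-(4-methoxyphenyl)-4H-chromen-4-one F5.
  - Hydrogenolysis (H2, 10% Pd/C, EtOAc) gives 5.

**Step 1.**
- What may go wrong: incomplete borate masking would allow methylation at O3 or double methylation.
- Fallback, from 1 to 2: exhaustive methylation (Me2SO4, K2CO3, acetone, reflux) gives 1-(2,3,4-trimethoxyphenyl)ethanone F6. BCl3 in CH2Cl2 then removes the methyl groups at O2 and O3 in turn, each through a chelate to the neighbouring oxygen, and leaves the O4 methyl ether, giving 2.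

## Further compounds

F1 | step 8 | 2-(4-{[7-methoxy-2-(4-methoxyphenyl)-4-oxo-5-(4,4,5,5-tetramethyl-1,3,2-dioxaborolan-2-yl)-4H-chromen-8-yl]oxy}phenyl)-4-oxo-5-(4,4,5,5-tetramethyl-1,3,2-dioxaborolan-2-yl)-4H-chromen-7-yl acetate | COc1ccc(-c2cc(=O)c3c(B4OC(C)(C)C(C)(C)O4)cc(OC)c(Oc4ccc(-c5cc(=O)c6c(B7OC(C)(C)C(C)(C)O7)cc(OC(C)=O)cc6o5)cc4)c3o2)cc1
F2 | step 5 | 7-hydroxy-2-(4-{[7-methoxy-2-(4-methoxyphenyl)-4-oxo-4H-chromen-8-yl]oxy}phenyl)chroman-4-one (racemic) | COc1ccc(-c2cc(=O)c3ccc(OC)c(Oc4ccc(C5CC(=O)c6ccc(O)cc6O5)cc4)c3o2)cc1
F3 | step 2 | 1-(3-benzyloxy-2-hydroxy-4-methoxyphenyl)ethanone | CC(=O)c1ccc(OC)c(OCc2ccccc2)c1O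
F4 | step 2 | (E)-1-(3-benzyloxy-2-hydroxy-4-methoxyphenyl)-3-(4-methoxyphenyl)prop-2-en-1-one | COc1ccc(/C=C/C(=O)c2ccc(OC)c(OCc3ccccc3)c2O)cc1
F5 | step 2 | 8-benzyloxy-7-methoxy-2-(4-methoxyphenyl)-4H-chromen-4-one | COc1ccc(-c2cc(=O)c3ccc(OC)c(OCc4ccccc4)c3o2)cc1
F6 | step 1 | 1-(2,3,4-trimethoxyphenyl)ethanone | CC(=O)c1ccc(OC)c(OC)c1OC
A1 | alternative 1 | methyl 4-{[5-(benzyloxy)-7-hydroxy-2-(4-methoxyphenyl)-4-oxo-4H-chromen-8-yl]oxy}benzoate | COc1ccc(-c2cc(=O)c3c(OCc4ccccc4)cc(O)c(Oc4ccc(C(=O)OC)cc4)c3o2)cc1
A2 | alternative 1 | methyl 4-[4-(benzyloxy)-2,6-dihydroxy-3-iodophenoxy]benzoate | COC(=O)c1ccc(Oc2c(O)cc(OCc3ccccc3)c(I)c2O)cc1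
A3 | alternative 1 | 1-ethynyl-4-methoxybenzene | C#Cc1ccc(OC)cc1
A4 | alternative 2 | tert-butyl 4-{[5-hydroxy-7-methoxy-2-(4-methoxyphenyl)-4-oxo-4H-chromen-8-yl]oxy}benzoate | COc1ccc(-c2cc(=O)c3c(O)cc(OC)c(Oc4ccc(C(=O)OC(C)(C)C)cc4)c3o2)cc1
A5 | alternative 2 | 5-bromo-2-(4-methoxyphenyl)-4H-pyran-4-one | COc1ccc(-c2cc(=O)c(Br)co2)cc1
A6 | alternative 2 | tert-butyl 4-{[(1Z,3Z)-2,4-dimethoxy-4-(trimethylsilyloxy)buta-1,3-dien-1-yl]oxy}benzoate | CO/C(O[Si](C)(C)C)=C/C(OC)=C/Oc1ccc(C(=O)OC(C)(C)C)cc1
A7 | alternative 3 | methyl 4-{[5,7-dimethoxy-2-(4-methoxyphenyl)-4-oxo-4H-chromen-8-yl]oxy}benzoate | COC(=O)c1ccc(Oc2c(OC)cc(OC)c3c2oc(-c2ccc(OC)cc2)cc3=O)cc1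
A8 | alternative 3 | methyl 4-{2,4-dimethoxy-5-[3-(4-methoxyphenyl)-3-oxopropanoyl]phenoxy}benzoate | COC(=O)c1ccc(Oc2cc(C(=O)CC(=O)c3ccc(OC)cc3)c(OC)cc2OC)cc1
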